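## Structural features

The target (19) is a depside: two benzene rings that share no bond other than an aryl ester. Ring A is a benzoic acid (carboxyl on C1) with a heptyl chain on C2, the ester oxygen on C4 and a free hydroxyl on C6. Ring B is a 2,4-dihydroxy-6-methylbenzoyl unit whose carbonyl carbon is bound to O4 of ring A. There is no stereocentre and no stereogenic double bond, so nothing has to be set or guarded against epimerisation. The fragile points are the inter-ring aryl ester, which hydroxide, alkoxides and amines cleave or transesterify, and the acid of ring A, which as the free 2,4-dihydroxy acid loses CO2 on heating or in strong acid; both rings are electron-rich and easily over-halogenated or oxidised. The real difficulty is regiochemical. Ring A needs three contiguous substituents (C2 heptyl, C1 carboxyl, C6 oxygen) plus a second oxygen at C4, and O4 alone must be acylated by a di-ortho-substituted benzoyl group while O6, the acid and both ring B phenols carry groups removable without touching the ester. The key step uses the fact that C2 and C1 of ring A are neighbours and that C1 is flanked on its other side by the C6 oxygen: this is the pattern left when a carbon nucleophile and then an electrophile add across a 3-alkoxyaryne, the oxygen steering the nucleophile to the far carbon. Atom by atom, the triflate-bearing carbon of 3 becomes C2, the iodine-bearing carbon becomes C1, the benzyloxy carbon next to iodine becomes C6 and the other benzyloxy carbon becomes C4, so 3 and 11 map onto ring A with no correction of connectivity needed.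

## Logic of the disconnections

19 back to 18. The three oxygen–benzyl bonds (two ethers on ring B, one ester on ring A) are cut last. The depside ester and the free acid tolerate neither base, nucleophile nor strong acid, and neutral hydrogenolysis is the one unmasking that leaves both alone. The gain is that every temporary group is of one kind and falls in a single operation. The demand is that 18 contains nothing else reducible, which holds (no alkene, no halide, no sulfur).

18 back to 13 and 16. The ester bond between the ring B carbonyl and O4 of ring A is cut, because it is the only bond joining the rings and cutting it gives two fragments of similar size. The forward step must acylate O4 in the presence of O6 and must activate a hindered acid. The first rests on O6 being hydrogen-bonded to, and flanked by, the ester carbonyl; the second is met by turning 16 into mixed anhydride 17 in the flask.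

13 back to 12 and then 11. The benzyl ester bond of 13 is cut, and before that the two benzyl ether bonds of 11 are restored. The aryne step needs both oxygens capped and non-acidic, while the coupling needs O4 free and the acid capped; with identical benzyl groups the only clean way between the two states is to strip both ethers and re-cap the acid alone. The demand is carboxylate-selective alkylation (a base that ionises only the acid) and gentle handling of 12, which is used without storage.

11 back to 3, 5 and 6. The aryl–heptyl bond at C2 and the aryl–carboxyl bond at C1 are cut together. This takes ring A back to a symmetrically 1,3,5-trioxygenated benzene and makes both carbon–carbon bonds in one pot through 7, 8, 9 and 10. The forward step must add 5 to the correct end of 8. Three design choices support that step: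
- 5 serves as both exchange reagent and nucleophile, so no foreign carbanion can be incorporated.
- 3 is added slowly to an excess of 5, so that 9 does not compete for 8 or exchange with unreacted 3.
- The leaving group is a triflate, which departs at low temperature while the nucleophile is already present.

3 back to 2 and then 1. The sulfur–oxygen bond of the triflate and then the carbon–iodine bond are cut. Because both spectator oxygens of 1 carry the same benzyl group, its two ortho positions are equivalent and either gives 2. The demand is that iodination goes ortho to the hydroxyl and not to C4 between the two benzyloxy groups.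

5 back to 4. The carbon–magnesium bond is cut; magnesium insertion into a primary bromide is routine.

16 back to 15 and then 14. Ring B is bought with its full substitution pattern; only two benzyl ether bonds are added and the ethyl ester bond is cut. The demand is hydrolysis of a di-ortho-substituted ester without loss of the benzyl ethers, which hydroxide in a dipolar aprotic medium meets.

## Other disconnections considered

Alternative 1: Ring A is built from open chains by cutting C2–C3, C3–C4, C5–C6 and C6–C1. In the forward step diazoketone A2 is irradiated; the Wolff shift (which makes C2–C3) gives a vinylketene that adds ethoxyethyne A3 in a (2+2) cycloaddition. Heating opens the cyclobutenone (four electrons) and recloses it (six electrons) to phenol A1 (Danheiser benzannulation).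
- In favour: the position of every ring A substituent follows from connectivity, with no reliance on aryne polarisation or on a selective iodination; on regiochemical certainty this plan is the better one. The acid also emerges already as its benzyl ester, so the free dihydroxy acid and the carboxylate-selective benzylation are avoided, which is also better.
- Against: the differentiation of the oxygens is the wrong way round for this target. In A1, O6 is free and O4 is an ethyl ether; freeing O4 would need a boron halide that endangers the benzyl ester, so a silyl or benzyl ynol ether would have to replace A3. A2 needs several steps of its own (a regiodefined heptyl-substituted ene-dicarbonyl, then diazo installation), plus photochemical equipment and a volatile alkyne.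
- Comparison: mechanistically both plans are one-pot cascades of comparable appeal, four bonds and a ring against two bonds on an existing ring. On step count to the coupling partner 13 the chosen plan should be shorter.

Alternative 2: The depside C–O bond and the ring B bond between the ester alpha carbon and the methyl-bearing carbon are cut, so ring B grows on O4. In the forward step diketo-dioxinone A5 is heated with 13; cycloreversion gives an acylketene that acylates O4, and triethylamine then drives aldol condensation and dehydration to A4. One hydrogenolysis of the benzyl ester would finish the synthesis.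
- In favour: the acylating agent is an unhindered, very electrophilic ketene, so transfer of a di-ortho-substituted aroyl group is avoided. Ring B needs no protecting groups, so steps 7 and 8 and two benzyl groups disappear; on protecting-group economy this plan is the better one. It uses the same ring A partner 13 and is compatible with the aryne key step.
- Against: the O4 over O6 selectivity requirement is unchanged (equal). The intermediate is an aryl ester of a triketo acid with a good phenoxide leaving group, so cyclisations that expel the ring A phenol (pyrone formation, Claisen closure to an acylphloroglucinol) can compete with the desired aldol. A5 is delicate and needs two or three steps from a commercial dioxinone.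
- Comparison: step count is about equal to steps 7–10 of the chosen plan, with more mechanistic risk in the ring-forming event.

Alternative 3: The ring B bonds C1–C2 and C5–C6 are cut with the ester already in place. In the forward step butynoate A7 is heated with diene A8; the diene terminus attacks the methyl-bearing alkyne carbon, the ketene acetal carbon bonds to the ester-bearing carbon, and acidic work-up aromatises the adduct to A6.
- In favour: the ester bond is formed earlier from an unhindered alkynoic acid, which is easier than the hindered acylation of the chosen plan (better on that point). The orientation of ring B follows from the polarity of diene and ynoate (equal to the chosen plan, where ring B is bought). Ring B emerges unprotected.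
- Against: A7 needs a ring A phenol with O6 and the acid capped and only O4 free, which costs extra differentiation steps. A beta-methyl ynoate is a sluggish dienophile, and its activated aryl ester can be attacked at the carbonyl by the nucleophilic diene. A8 has to be made from benzyl acetoacetate and is moisture-sensitive.
- Comparison: ring A still has to be made, so the alternative builds a ring that is commercially available as 14. The chosen plan is clearly shorter.

Key step: step 4

Remark on the chemistry: 1, 4, 6 and 14 are taken as purchasable; ring A is numbered from the carboxyl carbon (C1) with heptyl on C2; the target has no stereo-element, so no step has to control configuration.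

## Route

Step 1
Reactants: 1 3,5-bis(benzyloxy)phenol
Product: 2 3,5-bis(benzyloxy)-2-iodophenol
Conditions: NIS (1.0 equiv), CH2Cl2, −78 to 0 °C, dark
Reagents that add atoms: N-iodosuccinimide, O=C1CCC(=O)N1I
Why: Electrophilic aromatic iodination; in a non-coordinating solvent the phenolic OH hydrogen-bonds the succinimide carbonyl and delivers iodine to the adjacent carbon, and the two equivalent ortho sites (each para to a benzyloxy group) are less encumbered than C4, which lies between two benzyloxy groups. One equivalent of reagent at low temperature limits di-iodination.

Step 2
Reactants: 2 3,5-bis(benzyloxy)-2-iodophenol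
Product: 3 3,5-bis(benzyloxy)-2-iodophenyl trifluoromethanesulfonate
Conditions: Tf2O (1.2 equiv), pyridine, CH2Cl2, 0 °C
Reagents that add atoms: trifluoromethanesulfonic anhydride, O=S(=O)(OS(=O)(=O)C(F)(F)F)C(F)(F)F
Why: O-Sulfonylation of a phenol; the aryl iodide and the benzyl ethers are inert to the anhydride and the weak base.

Step 3
Reactants: 4 1-bromoheptane
Product: 5 heptylmagnesium bromide
Conditions: Mg turnings, I2 (cat.), THF, 25–45 °C; titrate
Reagents that add atoms: magnesium, [Mg]
Why: Grignard reagent formation by insertion of magnesium into a primary carbon–bromine bond.

Step 4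
Reactants: 3 3,5-bis(benzyloxy)-2-iodophenyl trifluoromethanesulfonate; 5 heptylmagnesium bromide; 6 carbon dioxide
Product: 11 2,4-bis(benzyloxy)-6-heptylbenzoic acid, via magnesiated aryl triflate 7 (not isolated), via 3,5-bis(benzyloxy)benzyne 8 (not isolated), via arylmagnesium bromide 9 (not isolated), via bromomagnesium carboxylate 10 (not isolated)
Conditions: 5 (3 equiv), THF, −78 °C, slow addition of 3, then to 0 °C; 6 (dry gas), −20 °C to rt; 1 M HCl
Reagents that add atoms: none
Why: Heptylmagnesium bromide 5 attacks the iodine of 3 (iodine–magnesium exchange), which is driven by the sp2 carbanion lying between two inductively withdrawing oxygens and gives 7 and 1-iodoheptane. 7 loses magnesium triflate by beta-elimination already at low temperature and releases aryne 8. A second equivalent of 5 adds across the strained triple bond (carbomagnesiation), and the resulting arylmagnesium 9 is carboxylated by 6 to 10, which aqueous acid turns into 11. The closest known reaction type is the carbomagnesiation of 3-alkoxyarynes generated from 2-haloaryl sulfonates by halogen–magnesium exchange, with electrophilic quench of the ortho-alkoxy arylmagnesium. No ring is closed and no stereocentre is formed. The selectivity that matters is the regiochemistry of addition to the unsymmetrical aryne: the benzyloxy group directly beside the triple bond polarises it by sigma-withdrawal, so the remote carbon is the more electrophilic terminus and the negative charge develops next to oxygen; the second benzyloxy group is one position further away and its weaker, opposite bias should not override this. Chemoselectivity rests on 5 being the only carbanion in the flask, on adding 3 slowly to an excess of 5 so that 9 neither exchanges with unreacted 3 nor competes for 8, and on the absence of any ester or other electrophile until 6 is admitted.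

Step 5
Reactants: 11 2,4-bis(benzyloxy)-6-heptylbenzoic acid
Product: 12 2-heptyl-4,6-dihydroxybenzoic acid
Conditions: H2 (1 atm), 10% Pd/C, EtOAc, rt; concentrate below 30 °C and use at once
Reagents that add atoms: none
Why: Hydrogenolysis of two aryl benzyl ethers; the alkyl chain and the acid are inert, and neutral conditions at room temperature avoid decarboxylation of the dihydroxy acid.

Step 6
Reactants: 12 2-heptyl-4,6-dihydroxybenzoic acid
Product: 13 benzyl 2-heptyl-4,6-dihydroxybenzoate
Conditions: BnBr (1.05 equiv), KHCO3 (1.2 equiv), DMF, rt
Reagents that add atoms: benzyl bromide, BrCc1ccccc1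
Why: SN2 O-alkylation of a carboxylate; hydrogencarbonate ionises only the carboxylic acid and not the phenols, so the ester forms without ether formation.

Step 7
Reactants: 14 ethyl 2,4-dihydroxy-6-methylbenzoate
Product: 15 ethyl 2,4-bis(benzyloxy)-6-methylbenzoate
Conditions: BnBr (2.5 equiv), K2CO3 (3 equiv), DMF, 70 °C
Reagents that add atoms: benzyl bromide, BrCc1ccccc1
Why: Williamson ether synthesis on both phenols; heating is needed to alkylate the hydroxyl that is hydrogen-bonded to the ester.

Step 8
Reactants: 15 ethyl 2,4-bis(benzyloxy)-6-methylbenzoate
Product: 16 2,4-bis(benzyloxy)-6-methylbenzoic acid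
Conditions: KOH, DMSO–H2O (4:1), 90 °C; then aq. HCl
Reagents that add atoms: potassium hydroxide, [K+].[OH-]
Why: Saponification of a di-ortho-substituted ester; poorly solvated hydroxide in aqueous DMSO forces acyl substitution, and benzyl ethers are stable to base.

Step 9
Reactants: 13 benzyl 2-heptyl-4,6-dihydroxybenzoate; 16 2,4-bis(benzyloxy)-6-methylbenzoic acid
Product: 18 benzyl 4-{[2,4-bis(benzyloxy)-6-methylbenzoyl]oxy}-2-heptyl-6-hydroxybenzoate, via mixed trifluoroacetic anhydride 17 (not isolated)
Conditions: 16, (CF3CO)2O (1.5 equiv), toluene, rt; then 13, rt; aq. NaHCO3 work-up
Reagents that add atoms: none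
Why: Mixed-anhydride esterification; the electron-rich aroyl trifluoroacetate 17 transfers its aroyl group to the free, unhindered C4 hydroxyl, while the C6 hydroxyl is hydrogen-bonded to and flanked by the benzyl ester and should stay free. Any phenolic trifluoroacetate is cleaved on the hydrogencarbonate wash.

Step 10
Reactants: 18 benzyl 4-{[2,4-bis(benzyloxy)-6-methylbenzoyl]oxy}-2-heptyl-6-hydroxybenzoate
Product: 19 4-[(2,4-dihydroxy-6-methylbenzoyl)oxy]-2-heptyl-6-hydroxybenzoic acid (target)
Conditions: H2 (1 atm), 10% Pd/C, EtOAc, rt
Reagents that add atoms: none
Why: Hydrogenolysis of two benzyl ethers and one benzyl ester in a neutral, non-nucleophilic solvent, so the inter-ring aryl ester is neither hydrolysed nor transesterified.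

## Compound list

1 | 3,5-bis(benzyloxy)phenol | Oc1cc(OCc2ccccc2)cc(OCc2ccccc2)c1 | starting material
2 | 3,5-bis(benzyloxy)-2-iodophenol | Oc1cc(OCc2ccccc2)cc(OCc2ccccc2)c1I | intermediate
3 | 3,5-bis(benzyloxy)-2-iodophenyl trifluoromethanesulfonate | O=S(=O)(Oc1cc(OCc2ccccc2)cc(OCc2ccccc2)c1I)C(F)(F)F | intermediate
4 | 1-bromoheptane | CCCCCCCBr | starting material
5 | heptylmagnesium bromide | CCCCCCC[Mg]Br | intermediate
6 | carbon dioxide | O=C=O | starting material
7 | 3,5-bis(benzyloxy)-2-(bromomagnesio)phenyl trifluoromethanesulfonate | O=S(=O)(Oc1cc(OCc2ccccc2)cc(OCc2ccccc2)c1[Mg]Br)C(F)(F)F | intermediate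
8 | 3,5-bis(benzyloxy)benzyne (1,2-didehydro-3,5-bis(benzyloxy)benzene) | C1#CC(OCc2ccccc2)=CC(OCc2ccccc2)=C1 | intermediate
9 | [2,4-bis(benzyloxy)-6-heptylphenyl]magnesium bromide | CCCCCCCc1cc(OCc2ccccc2)cc(OCc2ccccc2)c1[Mg]Br | intermediate
10 | bromomagnesium 2,4-bis(benzyloxy)-6-heptylbenzoate | CCCCCCCc1cc(OCc2ccccc2)cc(OCc2ccccc2)c1C(=O)O[Mg]Br | intermediate
11 | 2,4-bis(benzyloxy)-6-heptylbenzoic acid | CCCCCCCc1cc(OCc2ccccc2)cc(OCc2ccccc2)c1C(=O)O | intermediate
12 | 2-heptyl-4,6-dihydroxybenzoic acid | CCCCCCCc1cc(O)cc(O)c1C(=O)O | intermediate
13 | benzyl 2-heptyl-4,6-dihydroxybenzoate | CCCCCCCc1cc(O)cc(O)c1C(=O)OCc1ccccc1 | intermediate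
14 | ethyl 2,4-dihydroxy-6-methylbenzoate | CCOC(=O)c1c(C)cc(O)cc1O | starting material
15 | ethyl 2,4-bis(benzyloxy)-6-methylbenzoate | CCOC(=O)c1c(C)cc(OCc2ccccc2)cc1OCc1ccccc1 | intermediate
16 | 2,4-bis(benzyloxy)-6-methylbenzoic acid | Cc1cc(OCc2ccccc2)cc(OCc2ccccc2)c1C(=O)O | intermediate
17 | 2,4-bis(benzyloxy)-6-methylbenzoic trifluoroacetic anhydride | Cc1cc(OCc2ccccc2)cc(OCc2ccccc2)c1C(=O)OC(=O)C(F)(F)F | intermediate
18 | benzyl 4-{[2,4-bis(benzyloxy)-6-methylbenzoyl]oxy}-2-heptyl-6-hydroxybenzoate | CCCCCCCc1cc(OC(=O)c2c(C)cc(OCc3ccccc3)cc2OCc2ccccc2)cc(O)c1C(=O)OCc1ccccc1 | intermediate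
19 | 4-[(2,4-dihydroxy-6-methylbenzoyl)oxy]-2-heptyl-6-hydroxybenzoic acid | CCCCCCCc1cc(OC(=O)c2c(C)cc(O)cc2O)cc(O)c1C(=O)O | target

## Step count and risk

Total step count: 10. Longest linear sequence: 7 steps (steps 1, 2, 4, 5, 6, 9, 10, from 1 to 19). Step 3 and steps 7–8 are side branches.

Step 4 (key step). Three things are most likely to go wrong. Exchange by a primary alkyl Grignard at an iodide on a donor-rich ring may be sluggish. The arylmagnesium product may capture the aryne (biaryl formation) if the aryne is released faster than 5 can trap it. The sulfonyl sulfur may be attacked, which would return the phenoxide. A partial loss of regiocontrol is less likely but would give an inseparable isomeric acid. The fallback avoids arynes and reaches 11 from 1 by cross-coupling and formylation. 1 is triflated (Tf2O, pyridine) to 3,5-bis(benzyloxy)phenyl trifluoromethanesulfonate F1. Kumada coupling of F1 with 5 under PdCl2(dppf) catalysis in THF gives 1,3-bis(benzyloxy)-5-heptylbenzene F2. Vilsmeier–Haack formylation (POCl3, DMF) attacks the position para to one benzyloxy group and next to the heptyl chain rather than the position between the two ethers, giving 2,4-bis(benzyloxy)-6-heptylbenzaldehyde F3. Pinnick oxidation (NaClO2, NaH2PO4, 2-methylbut-2-ene) then gives 11, where the route is rejoined.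

Step 1. The likely failure is imperfect site selectivity: iodination at C4 between the two ethers, or a second iodination, because all three free ring positions are strongly activated. The fallback replaces electrophilic substitution by directed ortho-metalation and runs from 1 to 2. 1 is carbamoylated (ClC(=O)NEt2, K2CO3, MeCN) to 3,5-bis(benzyloxy)phenyl N,N-diethylcarbamate F4. Lithiation with s-BuLi/TMEDA in THF at −78 °C occurs at the carbon between the carbamate and a benzyloxy group, and I2 quench gives 3,5-bis(benzyloxy)-2-iodophenyl N,N-diethylcarbamate F5. Hydrolysis (NaOH, aqueous EtOH, reflux) then gives 2.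

Step 9. The likely failures are acylation at O6 or at both hydroxyls, and slow transfer of the hindered aroyl group with competing trifluoroacetylation. The fallback removes the selectivity question by differentiating the oxygens first; it runs from 13 and rejoins at 19.
- 13 is alkylated at the non-chelated hydroxyl (MOMCl, i-Pr2NEt, CH2Cl2, 0 °C) to benzyl 2-heptyl-6-hydroxy-4-(methoxymethoxy)benzoate F6.
- The remaining hydroxyl is benzylated (BnBr, K2CO3, DMF, 60 °C) to benzyl 2-(benzyloxy)-6-heptyl-4-(methoxymethoxy)benzoate F7.
- The acetal is removed (HCl, MeOH–THF, 40 °C; the hindered ester should not exchange) to give benzyl 2-(benzyloxy)-6-heptyl-4-hydroxybenzoate F8.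
- F8 is acylated with 16 through 17 as in step 9 to give benzyl 2-(benzyloxy)-4-{[2,4-bis(benzyloxy)-6-methylbenzoyl]oxy}-6-heptylbenzoate F9.
- Hydrogenolysis as in step 10 gives 19.

Step 6 (with the handling of 12 from step 5). The likely failures are alkylation of the para hydroxyl alongside the carboxylate and loss of CO2 from the free acid before it is capped. The fallback uses no alkyl halide and runs from 12 to 13. 12 is condensed with acetone (trifluoroacetic anhydride, trifluoroacetic acid, 0 °C to rt) to the stable 5-heptyl-7-hydroxy-2,2-dimethyl-4H-1,3-benzodioxin-4-one F10. Excess sodium benzyloxide (BnOH, NaH, THF, 50 °C) opens it by acyl substitution to 13.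

## Further compounds

F1 | step 4 | 3,5-bis(benzyloxy)phenyl trifluoromethanesulfonate | O=S(=O)(Oc1cc(OCc2ccccc2)cc(OCc2ccccc2)c1)C(F)(F)F
F2 | step 4 | 1,3-bis(benzyloxy)-5-heptylbenzene | CCCCCCCc1cc(OCc2ccccc2)cc(OCc2ccccc2)c1
F3 | step 4 | 2,4-bis(benzyloxy)-6-heptylbenzaldehyde | CCCCCCCc1cc(OCc2ccccc2)cc(OCc2ccccc2)c1C=O
F4 | step 1 | 3,5-bis(benzyloxy)phenyl N,N-diethylcarbamate | CCN(CC)C(=O)Oc1cc(OCc2ccccc2)cc(OCc2ccccc2)c1
F5 | step 1 | 3,5-bis(benzyloxy)-2-iodophenyl N,N-diethylcarbamate | CCN(CC)C(=O)Oc1cc(OCc2ccccc2)cc(OCc2ccccc2)c1I
F6 | step 9 | benzyl 2-heptyl-6-hydroxy-4-(methoxymethoxy)benzoate | CCCCCCCc1cc(OCOC)cc(O)c1C(=O)OCc1ccccc1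
F7 | step 9 | benzyl 2-(benzyloxy)-6-heptyl-4-(methoxymethoxy)benzoate | CCCCCCCc1cc(OCOC)cc(OCc2ccccc2)c1C(=O)OCc1ccccc1
F8 | step 9 | benzyl 2-(benzyloxy)-6-heptyl-4-hydroxybenzoate | CCCCCCCc1cc(O)cc(OCc2ccccc2)c1C(=O)OCc1ccccc1
F9 | step 9 | benzyl 2-(benzyloxy)-4-{[2,4-bis(benzyloxy)-6-methylbenzoyl]oxy}-6-heptylbenzoate | CCCCCCCc1cc(OC(=O)c2c(C)cc(OCc3ccccc3)cc2OCc2ccccc2)cc(OCc2ccccc2)c1C(=O)OCc1ccccc1
F10 | step 6 | 5-heptyl-7-hydroxy-2,2-dimethyl-4H-1,3-benzodioxin-4-one | CCCCCCCc1cc(O)cc2OC(C)(C)OC(=O)c12
A1 | alternative 1 | benzyl 4-ethoxy-2-heptyl-6-hydroxybenzoate | CCCCCCCc1cc(OCC)cc(O)c1C(=O)OCc1ccccc1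
A2 | alternative 1 | benzyl (2E)-5-diazo-3-heptyl-4-oxopent-2-enoate | CCCCCCC/C(=C\C(=O)OCc1ccccc1)C(=O)C=[N+]=[N-]
A3 | alternative 1 | ethoxyethyne | C#COCC
A4 | alternative 2 | benzyl 4-[(2,4-dihydroxy-6-methylbenzoyl)oxy]-2-heptyl-6-hydroxybenzoate | CCCCCCCc1cc(OC(=O)c2c(C)cc(O)cc2O)cc(O)c1C(=O)OCc1ccccc1
A5 | alternative 2 | 6-(2,4-dioxopentyl)-2,2-dimethyl-4H-1,3-dioxin-4-one | CC(=O)CC(=O)CC1=CC(=O)OC(C)(C)O1
A6 | alternative 3 | benzyl 2-(benzyloxy)-4-[(2,4-dihydroxy-6-methylbenzoyl)oxy]-6-heptylbenzoate | CCCCCCCc1cc(OC(=O)c2c(C)cc(O)cc2O)cc(OCc2ccccc2)c1C(=O)OCc1ccccc1
A7 | alternative 3 | benzyl 2-(benzyloxy)-4-(but-2-ynoyloxy)-6-heptylbenzoate | CCCCCCCc1cc(OC(=O)C#CC)cc(OCc2ccccc2)c1C(=O)OCc1ccccc1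
A8 | alternative 3 | 1-(benzyloxy)-1,3-bis(trimethylsilyloxy)buta-1,3-diene (ketene acetal geometry not defined, lost on aromatisation) | C=C(O[Si](C)(C)C)C=C(OCc1ccccc1)O[Si](C)(C)C
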